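Percent of the starting material charged is the unit here, and one side product counts as two.

| setting | north-east | gamma | alpha |
|---|---|---|---|
| starting material | 0.10 M | 0.10 M | 0.10 M |
| reagent | 0.048 M | 0.0950 M | 0.0950 M |
| temperature | −20 °C | −20 °C | 20 °C |
| remark | run made earlier |  |  |
| time |  | 10 h | 10 h |

north-east run (percent of the starting material charged)

| time / h | target / % | side product / % | over-reaction product / % |
|---|---|---|---|
| 0.250 | 0.9 | 6.2 | 0.1 |
| 0.417 | 2.4 | 11.5 | 0 |
| 0.667 | 3.1 | 15.9 | 0 |
| 1.00 | 4.9 | 21.2 | 0.4 |
| 2.00 | 7.7 | 34.9 | 0.7 |
| 3.00 | 10.2 | 41.9 | 0.9 |

(standard deviation of a reading: 0.5 percentage points)

- percentages count the starting material that a species holds: one side product counts as two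
- the earlier runs do not show what temperature does; that part of a forecast is a guess

1. the winner by share of target in all that became target or side product or over-reaction product; "neither" if no more than 2 percentage points parts them (gamma / alpha / neither)
2. share of target in all that became target or side product or over-reaction product, gamma
3. share of target in all that became target or side product or over-reaction product, alpha

Over-reaction product was once target, so the two together are the path through reagent. The readings suggest this path is first order in [starting material] and in [reagent], though with scatter. The side path looks second order in [starting material]. The ratio of the paths should then follow [reagent]/[starting material]. The north-east reading at 3.00 h gives 0.552 for the branch factor, a selectivity factor: path through reagent over side product, divided by the charged [reagent]/[starting material].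

Gamma is charged at 0.950, so its path ratio should be 0.524. Target and over-reaction product together then hold 34.4% of the products. That is my ceiling on gamma's share, reached if no target is lost.

Two chemists part here. The first says that forming gamma's target takes 0.0344 M of reagent, less than the 0.0950 M charged. Reagent should therefore be left over, and in the hot flask it has hours to attack target. The second answers that no run measures reagent, and that over-reaction needs it. If hot reagent disappears by some other way, target survives. So the second holds gamma's share under 34.4%. That figure comes from a reading at −20 °C, so it is no bound on alpha, and putting alpha no lower than gamma is a guess about temperature. This reckoning is the one kept here.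

The forecast, the first chemist's number, says gamma, with 22% and 9%, because “leftover reagent keeps converting target to over-reaction for hours”.

The flasks give 19.7% for gamma and 25.7% for alpha, so alpha wins.

    starting material + reagent → target (k = 3.80 × 10⁻⁴ M⁻¹ s⁻¹, Ea = 62.0 kJ mol⁻¹)
    2 reagent → self-condensation product (k = 2.30 × 10⁻⁴ M⁻¹ s⁻¹, Ea = 66.0 kJ mol⁻¹)
    reagent + target → over-reaction product (k = 5.90 × 10⁻⁴ M⁻¹ s⁻¹, Ea = 52.0 kJ mol⁻¹)
    2 starting material → side product (k = 4.00 × 10⁻⁴ M⁻¹ s⁻¹, Ea = 47.0 kJ mol⁻¹)
    (constants at −20 °C)

Gamma's path ratio comes out at 0.507 against the 0.524 reckoned. Alpha's lead comes from the difference in temperature: its share of 25.7% falls to 19.7% without that difference. The first view has its region in gamma, which keeps 22% of its reagent at 10.0 h. There the length of the run and the depletion of reagent act together: a run ten times as long gives 10.6%, and without the depletion the share is 14.5%. Alpha's own branch factor is 0.685, higher than the one read at −20 °C. For a flask like alpha charged with 0.38 M of reagent, it gives a path ratio of 2.60, and that flask holds 2.11.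

The data were computed with made-up constants; noise was put on by code.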